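At early times in delta the substrate falls and target rises with it: at 10.0 h there is 55% substrate and 9% target. Delta is the flask I am asked about, and I have it and zeta to work from.

all flasks: substrate 0.30 M; partner A 0.285 M
- delta: partner B 0.90 M; protic impurity 0.030 M; temperature 5 °C; the very flask that is asked about, followed so far
- zeta: partner B 0.90 M; protic impurity 0.060 M; temperature 0 °C; run made earlier
- flask: partner B 0.900 M; protic impurity 0.0300 M; temperature 5 °C; time 8.0 d

| run | time / h | target / % | substrate / % |
|---|---|---|---|
| delta | 10.0 | 9 | 55 |
| delta | 20.0 | 13 | 37 |
| delta | 30.0 | 13 | 24 |
| delta | 60.0 | 21 | 9 |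
| delta | 120 | 20 | 0 |
| zeta | 2.00 | 0 | 90 |
| zeta | 4.00 | 3 | 85 |
| zeta | 6.00 | 2 | 77 |
| zeta | 8.00 | 2 | 69 |
| zeta | 10.0 | 3 | 68 |

(readings scatter by 2 percentage points)

- north-east: at 8.0 d raise the temperature by 20 K, then wait 2.5 d
- north: at 8.0 d add substrate, 50.0% of the amount charged, then wait 2.5 d
- west: change nothing and wait 2.5 d more
- south-east: at 8.0 d add partner A, 50.0% of the amount charged, then wait 2.5 d

- additions bring no volume worth counting
- the analysis behind the earlier runs scatters by 2 percentage points, standard deviation
- a reading or a percentage of target counts all its forms, free or not

- target, in percent of the substrate first charged, at 8.0 d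
- the option that brings most further target ("none" if no option brings more than 2 percentage points) (north-east / north / west / south-east / none)
- target present, in percent of the substrate first charged, after north-east
- target present, in percent of the substrate first charged, after south-east

I build the flask up one process at a time. First I take the main step alone, substrate and partner A giving target one to one. Partner A would then be the limiting reagent, and target would stop at:

95.0% of the substrate charged

Next I add the protic impurity as a small correction. If it takes partner A one to one, the ceiling drops to:

85.0%

That is a small change, and the delta readings are far below it. At 120 h the substrate stands at 0% and target at 20%, so some further process holds the rest out of sight.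

I measure that process with the unseen ratio, the substrate gone but not read as target, per part of target 4.00. The ratio at 10.0 h reads the same:

4.00

With the substrate read at 0%, target at 8.0 d is:

20.0%

Waiting or adding partner A leaves that figure where it is, as I reckon it.

Last comes temperature. Colder zeta reads a higher ratio at 10.0 h, 9.67, though it also holds more impurity. Its target reading is small, so I raise it by one standard deviation, which gives a cautious ratio of 5.40, still more than delta's. The rise of 20 K is 4 times the gap between the two runs, so I apply the same factor 4 times:

1.20, so target 45.4%

This assumes the unseen material can come back. Heat would then gain 25 percentage points. North brings 10 points if partner A still stands free, which no reading shows, and that is less than heat. I choose north-east.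

The forecast gives 20% now, 20% after north-east and 20% after south-east, and it names north as best: “Heating gives nothing either”.

The flask holds 18.5% at 8.0 d, 51.0% after north-east and 21.5% after south-east. The best option is north-east, with a gain of 32 points, against 0.26 points for north.

    2 second intermediate → homo product (k = 0.00420 L mol⁻¹ h⁻¹, Ea = 69.0 kJ mol⁻¹)
    open intermediate + second intermediate → target (k = 0.380 L mol⁻¹ h⁻¹, Ea = 74.0 kJ mol⁻¹)
    target ⇌ isomer of the product (K = 3.70, k = 0.200 h⁻¹, Ea = 97.0 kJ mol⁻¹, ΔH = −56.0 kJ mol⁻¹)
    substrate + partner B → open intermediate (k = 0.0890 L mol⁻¹ h⁻¹, Ea = 62.0 kJ mol⁻¹)
    partner A + protic impurity → quenched reagent (k = 0.340 L mol⁻¹ h⁻¹, Ea = 78.0 kJ mol⁻¹)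
    partner B + partner A → second intermediate (k = 0.260 L mol⁻¹ h⁻¹, Ea = 68.0 kJ mol⁻¹)
    partner A + target ⇌ idle adduct, settled at all times (K = 3.80 L mol⁻¹, ΔH = −29.0 kJ mol⁻¹)
    (constants at 5 °C)

The unseen ratio is 4.41 in the flask at 8.0 d and 0.961 after north-east. At 192 h the flask's unseen part holds 68.0% isomer of the product beside 13.3% open intermediate, and target and isomer relax with a half-life of 2.73 h, shorter than 8.0 d. The loss of target to isomer, both ways, is the main reason for the low figure: with that step struck out, the flask holds 86.5% target at 8.0 d, not 18.5%. The falling back of isomer to target is part of what north-east does: with that step struck out, north-east brings −0.13 points, not 32 points. In a repeat of the flask at 20 °C, the unseen ratio is 1.37.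

The readings come from a simulation from invented constants, noise included.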